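**Retrosynthetic overview**
1. Target 12 ⇐ alkene saturation plus hydrogenolysis of three O-benzyl groups of the (S,E)-allylic acetate 10; the acetate is kept.
2. 10 ⇐ cross-metathesis of the chiral branched allylic acetate 8 with 10-undecen-1-ol (adds C4–C13 of the side chain).
3. 8 ⇐ key C–O bond: enantioselective branched allylic C–H acetoxylation of the homoallyl arene 6 with acetic acid (sets the only stereocenter).
4. 6 ⇐ lateral lithiation/allylation of tribenzyl orsellinate 3 ⇐ orsellinic acid + benzyl bromide.
5. No ring is formed; the benzene ring is bought intact.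

Assumption: orsellinic acid is taken as a commercial starting material. L* in step 3 is a new sulfoxide–olefin ligand, methyl (E)-3-[2-(tert-butylsulfinyl)phenyl]acrylate, used as one sulfur enantiomer; which antipode gives (S)-8 cannot be predicted and is fixed by screening.

**Step 1**
Reactants: 1 orsellinic acid (2,4-dihydroxy-6-methylbenzoic acid); 2 benzyl bromide
Product: 3 benzyl 2,4-bis(benzyloxy)-6-methylbenzoate
Conditions: BnBr (3.6 equiv), K2CO3 (4.5 equiv), TBAI (5 mol%), DMF, rt then 70 °C, 16 h
Reagents that add atoms: benzyl bromide, BrCc1ccccc1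
Why: Carboxylate O-alkylation at rt (which blocks decarboxylation) followed by Williamson etherification of both phenols on heating, the hydrogen-bonded 2-OH reacting last.

**Step 2**
Reactants: 3 benzyl 2,4-bis(benzyloxy)-6-methylbenzoate; 4 allyl bromide
Product: 6 benzyl 2,4-bis(benzyloxy)-6-(but-3-en-1-yl)benzoate, via lithiated toluate 5 (not isolated)
Conditions: LDA (1.2 equiv), THF, –78 °C, 30 min; allyl bromide (1.5 equiv), –78 to –40 °C
Reagents that add atoms: allyl bromide, C=CCBr
Why: Lateral (benzylic) lithiation of an ortho-toluate gives an ester-stabilised benzylic anion that is alkylated by SN2 on allyl bromide, while the 2,6-disubstituted ester is too hindered to self-condense at –78 °C.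

**Step 3**
Reactants: 6 benzyl 2,4-bis(benzyloxy)-6-(but-3-en-1-yl)benzoate; 7 acetic acid
Product: 8 benzyl 6-[(2S)-2-acetoxybut-3-en-1-yl]-2,4-bis(benzyloxy)benzoate
Conditions: Pd(OAc)2 (10 mol%), L* (12 mol%), 2,6-dimethyl-1,4-benzoquinone (1.5 equiv), AcOH (10 equiv), 4 Å MS, 1,4-dioxane, 40 °C, 48 h
Reagents that add atoms: acetic acid, CC(=O)O
Why: Proposed new method: enantioselective branched allylic C–H acetoxylation, in which sulfoxide-bound electrophilic Pd(OAc)2 cleaves the allylic C–H bond of the coordinated terminal alkene by acetate-assisted deprotonation to give a π-allyl-Pd(OAc) species, and the tethered electron-poor alkene of L* then binds Pd as the π-acid (the role free benzoquinone plays in the racemic reaction) and triggers inner-sphere C–O reductive elimination of acetate onto the substituted allyl terminus inside a chiral pocket, so that the fast η3–η1–η3 equilibration of the allyl faces is resolved under Curtin–Hammett control to the (S)-acetate while the hindered 2,6-dimethylbenzoquinone only reoxidises Pd(0); the closest known reaction type is the racemic Pd(II)/bis-sulfoxide/benzoquinone branched allylic C–H acetoxylation of terminal alkenes (White-type allylic C–H oxidation), whose chiral-Lewis-acid variant gives only moderate ee.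

**Step 4**
Reactants: 8 benzyl 6-[(2S)-2-acetoxybut-3-en-1-yl]-2,4-bis(benzyloxy)benzoate; 9 10-undecen-1-ol
Product: 10 benzyl 6-[(2S,3E)-2-acetoxy-13-hydroxytridec-3-en-1-yl]-2,4-bis(benzyloxy)benzoate
Conditions: Hoveyda–Grubbs II (5 mol%), 9 (3 equiv), 1,4-benzoquinone (10 mol%), CH2Cl2, 40 °C, 12 h
Reagents that add atoms: 10-undecen-1-ol, C=CCCCCCCCCCO
Why: Olefin cross-metathesis of a slow-dimerising secondary allylic acetate with an excess of a fast terminal alkene gives the E-1,2-disubstituted alkene with loss of ethene; the stereocenter is not touched and benzoquinone suppresses Ru–H alkene migration.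

**Step 5**
Reactants: 10 benzyl 6-[(2S,3E)-2-acetoxy-13-hydroxytridec-3-en-1-yl]-2,4-bis(benzyloxy)benzoate
Product: 12 2-[(2R)-2-acetoxy-13-hydroxytridecyl]-4,6-dihydroxybenzoic acid (target), via saturated tribenzyl acetate 11 (not isolated)
Conditions: H2 (1 atm), 5% Rh/Al2O3, EtOAc, rt, 2 h; then 10% Pd/C and EtOH added, H2 (1 atm), rt, 6 h
Reagents that add atoms: none
Why: Catalytic hydrogenation on Rh saturates the alkene with little allylic C–O hydrogenolysis, then Pd-catalysed hydrogenolysis removes the benzyl ester and both aryl benzyl ethers; the acetate and the C–O stereocenter are inert, and the descriptor changes from S to R only because the CIP priorities change.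

**Compound list**
1 | orsellinic acid (2,4-dihydroxy-6-methylbenzoic acid) | Cc1cc(O)cc(O)c1C(=O)O | starting material
2 | benzyl bromide | BrCc1ccccc1 | starting material
3 | benzyl 2,4-bis(benzyloxy)-6-methylbenzoate | Cc1cc(OCc2ccccc2)cc(OCc2ccccc2)c1C(=O)OCc1ccccc1 | intermediate
4 | allyl bromide | C=CCBr | starting material
5 | benzyl 2,4-bis(benzyloxy)-6-(lithiomethyl)benzoate (lithiated toluate) | [Li]Cc1cc(OCc2ccccc2)cc(OCc2ccccc2)c1C(=O)OCc1ccccc1 | intermediate
6 | benzyl 2,4-bis(benzyloxy)-6-(but-3-en-1-yl)benzoate | C=CCCc1cc(OCc2ccccc2)cc(OCc2ccccc2)c1C(=O)OCc1ccccc1 | intermediate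
7 | acetic acid | CC(=O)O | starting material
8 | benzyl 6-[(2S)-2-acetoxybut-3-en-1-yl]-2,4-bis(benzyloxy)benzoate | CC(=O)O[C@H](C=C)Cc1cc(OCc2ccccc2)cc(OCc2ccccc2)c1C(=O)OCc1ccccc1 | intermediate
9 | 10-undecen-1-ol | C=CCCCCCCCCCO | starting material
10 | benzyl 6-[(2S,3E)-2-acetoxy-13-hydroxytridec-3-en-1-yl]-2,4-bis(benzyloxy)benzoate | CC(=O)O[C@H](/C=C/CCCCCCCCCO)Cc1cc(OCc2ccccc2)cc(OCc2ccccc2)c1C(=O)OCc1ccccc1 | intermediate
11 | benzyl 6-[(2R)-2-acetoxy-13-hydroxytridecyl]-2,4-bis(benzyloxy)benzoate | CC(=O)O[C@H](CCCCCCCCCCCO)Cc1cc(OCc2ccccc2)cc(OCc2ccccc2)c1C(=O)OCc1ccccc1 | intermediate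
12 | 2-[(2R)-2-acetoxy-13-hydroxytridecyl]-4,6-dihydroxybenzoic acid | CC(=O)O[C@H](CCCCCCCCCCCO)Cc1cc(O)cc(O)c1C(=O)O | target

**Step count**
Total steps: 5. Longest linear sequence: 5 (1 → 3 → 6 → 8 → 10 → 12).

**Three steps most likely to fail**

Step 3 (the proposed new reaction; risks are low ee, linear acetate, or diene formation by β-hydride loss). The fallback uses known chemistry, sets out from 3 and comes back at 8. Compound 3 is lithiated as in step 2 (LDA, THF, –78 °C, via 5) and alkylated with 3-bromo-1-(trimethylsilyl)prop-1-yne to give benzyl 2,4-bis(benzyloxy)-6-[4-(trimethylsilyl)but-3-yn-1-yl]benzoate F1. Desilylation (TBAF buffered with AcOH, THF, 0 °C) gives benzyl 2,4-bis(benzyloxy)-6-(but-3-yn-1-yl)benzoate F2. The Rh(I)/DIOP-catalysed redox-neutral coupling of a terminal alkyne with a carboxylic acid ([Rh(cod)Cl]2, DIOP-type bisphosphine of the antipode that gives S, AcOH, 1,2-dichloroethane, 70 °C) then isomerises the alkyne to the terminal allene and adds acetic acid at the substituted carbon to give 8. This sample also serves as the reference for ee and absolute sense of the step 3 product.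

Step 2 (benzyl ester may self-condense or be deprotonated at its OCH2Ph). The fallback sets out from 3 and comes back at 6. Saponification of 3 (KOH, DMSO–H2O, 90 °C) gives 2,4-bis(benzyloxy)-6-methylbenzoic acid F3. Its carboxylate/benzylic dianion (LDA, 2.2 equiv, THF, –78 °C) has no electrophilic ester and is alkylated with allyl bromide to give 2,4-bis(benzyloxy)-6-(but-3-en-1-yl)benzoic acid F4. Re-esterification (BnBr, K2CO3, DMF, rt) gives 6.

Step 5 (allylic C–O hydrogenolysis before the alkene is saturated would destroy the stereocenter). The fallback sets out from 10 and comes back at 11, then 12. The alkene is reduced without any metal surface by diimide (2-nitrobenzenesulfonyl hydrazide, Et3N, CH2Cl2, rt), and 11 is isolated. With no allylic system left, 11 is debenzylated by ordinary hydrogenolysis (H2, Pd/C, EtOAc–EtOH, rt) to 12. This fallback makes no new compound F0.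

**Further compounds**
F1 | step 3 | benzyl 2,4-bis(benzyloxy)-6-[4-(trimethylsilyl)but-3-yn-1-yl]benzoate | C[Si](C)(C)C#CCCc1cc(OCc2ccccc2)cc(OCc2ccccc2)c1C(=O)OCc1ccccc1
F2 | step 3 | benzyl 2,4-bis(benzyloxy)-6-(but-3-yn-1-yl)benzoate | C#CCCc1cc(OCc2ccccc2)cc(OCc2ccccc2)c1C(=O)OCc1ccccc1
F3 | step 2 | 2,4-bis(benzyloxy)-6-methylbenzoic acid | Cc1cc(OCc2ccccc2)cc(OCc2ccccc2)c1C(=O)O
F4 | step 2 | 2,4-bis(benzyloxy)-6-(but-3-en-1-yl)benzoic acid | C=CCCc1cc(OCc2ccccc2)cc(OCc2ccccc2)c1C(=O)O
F0 | step 5 | none | none
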